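At early times the electrophile looks simple: the first reading of the dawn run gives a decay of 0.439 d⁻¹ at 0.090 M of nucleophile, so a reading of 4.87 L mol⁻¹ d⁻¹ for the rate constant.

all flasks: electrophile 0.050 M
- dawn: nucleophile 0.090 M; run made earlier
- spring: nucleophile 0.35 M; run made earlier
- Saturday's: nucleophile 0.0600 M; time 10 d
- Thursday's: nucleophile 0.120 M; time 10 d
- Sunday's: nucleophile 0.240 M; time 10 d

- dawn (time / d: electrophile / %, target / %): 1.25: 57.8, 37.9; 2.50: 38.3, 48.5; 4.00: 25.2, 54.6; 5.00: 21.1, 56.9
- spring (time / d: electrophile / %, target / %): 1.25: 9.7, 85.1; 2.50: 0, 92.8; 4.00: 0, 92.9; 5.00: 0.1, 93.4

(readings scatter by 0.5 percentage points)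



1. part of the electrophile that has reacted at the end, Saturday's
2. part of the electrophile that has reacted at the end, Thursday's
3. part of the electrophile that has reacted at the end, Sunday's
4. what raising the concentration of nucleophile from its lowest to its highest value here does to the part of the electrophile that has reacted (changes below 5 percentage points count as none) (it falls / it rises / no change)

Two chemists argue over Saturday's flask, which has 0.0600 M of nucleophile on 0.050 M of electrophile. The first holds that the nucleophile is in excess and the clock counts. Treating the decay as pseudo-first-order at the charged nucleophile, the half-life is 2.37 d, short against 10 d, so on this view a fraction 0.946 of Saturday's electrophile reacts by then.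

The second chemist, who made the forecast, points to the end of the dawn run, where the decay has dropped to 0.178 d⁻¹, and argues that “the decay fits about two nucleophile per electrophile”. The forecast therefore reads 68% for Saturday's, 97% for Thursday's and 100% for Sunday's, and says it rises.

I take that count and make one number of it: 0.600 for Saturday's. This is the cover, the nucleophile charged over twice the electrophile charged, which is the fraction of the electrophile that the main step can serve on that count. It counts the main step and no other, and it stands below the forecast's 68% for Saturday's. On that count the crossing stands at 1: below it the nucleophile is the limiting reagent, above it the electrophile is. Thursday's cover is 1.20 and Sunday's is 2.40, so Saturday's lies below the crossing and Sunday's above it.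

The reacted part of the electrophile comes to 76.3% for Saturday's, 98.1% for Thursday's and >99.9% for Sunday's; with more nucleophile it rises, by 24 percentage points, and the forecast stands 8.3 points low on Saturday's. Saturday's ends with 5.7% of its nucleophile free, which favours the second chemist there. The first keeps the ground above the crossing: Sunday's, at cover 2.40, has 0% electrophile left with half of its nucleophile free. Saturday's cover of 0.600 meets a main-step fraction of 0.565, target plus half the side product, which holds two electrophile. Saturday's reacted part stands higher than that cover.

    nucleophile + acid set free ⇌ protonated nucleophile, settled at all times (K = 57000 L mol⁻¹)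
    electrophile + target → side product (k = 3.30 × 10⁻⁵ L mol⁻¹ s⁻¹)
    acid set free → by-product carried off (k = 1.10 × 10⁻⁵ s⁻¹)
    electrophile + nucleophile → acid set free + target (k = 8.90 × 10⁻⁵ L mol⁻¹ s⁻¹)
    nucleophile ⇌ dormant form (K = 0.220, k = 5.10 × 10⁻⁵ s⁻¹)

The neighbour of Saturday's with 0.024 M of nucleophile has a cover of 0.240, below the crossing, so the main step should serve about that fraction. The computed flask has target 11.3% and side product 26.7%, a main-step fraction of 0.246, and 38.1% of the electrophile reacted.

The runs come from a simulation with made-up constants; scatter was added.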